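(The constants are assumed; no experiment stands behind them.)

Two substrates totalling 1.22 M cannot both finish on 0.793 M of coupling partner, the limiting reagent, so we reckon what each mole of target costs in partner.

    starting material + free catalyst ⇌ catalyst intermediate A (K1 = 4.1 M⁻¹, k1 = 2300 M⁻¹ s⁻¹)
    coupling partner + catalyst intermediate A → free catalyst + target (k2 = 67 M⁻¹ s⁻¹)
    second substrate + free catalyst ⇌ catalyst intermediate B (K3 = 2.5 M⁻¹, k3 = 150 M⁻¹ s⁻¹)
    coupling partner + catalyst intermediate B → free catalyst + second product (k4 = 1400 M⁻¹ s⁻¹)
    coupling partner → decomposed reagent (k5 = 0.016 s⁻¹)
    crystals ⇌ target, rate k6*(cs6 - [target]) while solid is left; crystals form when [target] > cs6 (cs6 = 9.7 mM, k6 = 0.47 s⁻¹)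

starting material 0.61 M; second substrate 1.00 equiv; coupling partner 1.30 equiv; free catalyst 0.078 mol%; time 1.5 min

- for target the crystals are counted in
- as a solid, counted per litre of solution: crystals
- the reaction counts as stopped when no species that holds the starting material changes by six tenths of a point or more over the second half of the time
- run time (flask): 1.5 min

- at 1.5 min, what has stopped the reaction, if anything has (all of the starting material has reacted / forward and back rates have come level / no working catalyst is left / the coupling partner has run out first / it is still moving)
- amount of target at 1.5 min, in percent of the starting material charged

Catalyst intermediate A falls back at 561 s⁻¹, faster than the 53.1 s⁻¹ at which it goes on at the start, so we treat it as a pre-equilibrium. Catalyst intermediate B goes on at 1110 s⁻¹ at the start, faster than it falls back at 60.0 s⁻¹.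

Dividing rate by rate removes time. The selectivity factor, target rate over second product rate, is 1.83 M⁻¹ times c(starting material)/c(second substrate) times the sum of c(coupling partner) and 0.0429 M. With the substrate ratio held at its charge, it starts at 1.53 and falls in a straight line as partner is used.

Free catalyst starts near 0.136 mM. On our reckoning, target then forms at 18.1 mM s⁻¹, second product at 11.8 mM s⁻¹ and decomposed reagent at 12.7 mM s⁻¹. So the target curve starts steeply. Its rate crosses that of second product at about 0.114 min, and it bends near 0.311 min, the time the charge lasts at the starting pace.

For the level, we take the selectivity factor at half the partner, 0.805. With the substrates at their charge, we put the share of catalyst in intermediate A at 60.6%, midway between a balance with catalyst intermediate B left out and one with it at equilibrium. Decomposition then costs 0.828 per target. That gives 3.07 moles of coupling partner spent per mole of target, the partner cost, and so 42.3% target.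

The forecast says the coupling partner has run out first, “leaving both substrates unfinished”, and gives 38% target, which is lower than our figure.

The flask gives the coupling partner has run out first and 39.3%, 3 percentage points below our reckoning. At 0.272 min, catalyst intermediate A falls back 28 times faster than it goes on. Coupling partner stands at 0% at 1.50 min, so this flask spent 3.31 moles of it per mole of target, against our partner cost of 3.07. With 2.50 equiv of second substrate, we reckon the neighbour flask at a partner cost of 5.06, hence 25.7% target. Computed, that neighbour flask gives 23.9%.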